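## Analysis of the target

The target 27 is a cyclobutane in which all four ring carbons are stereocentres. With the ring numbered so that C1 and C2 are the two CH–CO2H carbons and C3 and C4 the two quaternary carbons, C3 and C4 each carry a methyl group and a 4-methoxy-3-methyl-2-oxo-2H-pyran-6-yl ring bound through C6'. The two carboxyl groups are cis to each other and cis to both methyl groups, and the two pyranones share the opposite face. A mirror plane through the midpoints of C1–C2 and C3–C4 makes the compound meso, so only relative configuration has to be controlled. The 2-pyranones are vinylogous lactones that hydroxide and alkoxide open, that hydrides and dissolving metals reduce and that react photochemically, and the cis-1,2-diacid can close to an anhydride or epimerise under forcing conditions. The difficulty lies in two adjacent quaternary carbons inside a four-membered ring, with two methyls and two carboxyls crowded on one face. The strategy rests on C1 and C2: both are α-carbons of carboxyl groups and so have the same nucleophilic polarity, they are the only ring carbons that bear hydrogen, and a three-atom imide bridge across the two carboxyls forces them cis.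

## Retrosynthetic reasoning

**27 back to 21.** No carbon–carbon bond is cut. The two carboxyl groups are tied back, by way of 26, 25, 23 and 22, into the N-(4-methoxybenzyl) imide 21. An imide is preferred to an anhydride because its α-hydrogens can be removed by amide bases without ring opening, and because the nitrogen substituent can later be exchanged for an activating carbamate. The forward sequence has to remove the benzyl group, activate the imide and open it without exposing the pyranones to hot hydroxide.

**21 back to 19.** The C1–C2 bond is cut. Cutting C3–C4 would require a bond between two quaternary carbons with both stereocentres set in the bond-forming event. Cutting C1–C4 together with C2–C3 leads to a photocycloaddition in the presence of the pyranone chromophores. The chosen cut leaves the seven-membered imide 19, which has no small ring and already carries C3 and C4 as a meso pair. The forward reaction joins two carbons of like polarity, so it must be an oxidation of bis-enolate 20. It has to close the four-membered ring across the seven-membered ring and place the imide bridge on the methyl face.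

**19 back to 14 and 15.** The two C–N bonds of the imide are cut, which leads through amic acid 17 and the cyclic anhydride 16 to the meso diacid 14 and amine 15. The anhydride stage allows exactly one of the two equivalent carboxyls to be turned into the amide.

**14 back to 11.** The two carboxyl carbons are reconnected as the double bond of cyclohexene 11. In an open chain the meso relation of C3 and C4 could only come from dimerising two tertiary centres, which gives no control over meso versus racemic and must join two fully substituted carbons. In a six-membered ring the same relation is simply cis, and ring cleavage by ozonolysis and oxidation passes it on unchanged.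

**11 back to 5 and 6.** Each pyranone is cut at the lactone bond O1'–C2' and at C5'–C6', and the methyl ether is removed. The forward sequence adds the terminal carbon of dianion 7 to each formyl carbon of 5 to give 8, oxidises to 9, lactonises to 10 and methylates. The aldehyde carbons become C6', so the pyranones grow directly on the quaternary carbons.

**5 back to 3.** Adjustment of oxidation level through diol 4. The aldehyde level is needed because a cis-diacyl derivative at the acid level would collapse to the anhydride after the first acylation.

**3 back to 1 and 2.** The two ring bonds made in a Diels–Alder reaction are cut. The dienophile 2 is a cyclic Z-alkene, so suprafacial addition of 1 fixes the two methyl-bearing quaternary carbons cis with no selectivity question.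

## Alternatives that were turned down

Alternative 1: Both pyranones are cut at C5'–C6' and O1'–C2', leaving a cyclobutane cis-dialdehyde A2 with C1 and C2 carried as an acetonide-protected diol. In the forward key step A2 would react twice with the silyloxy diene A3 under Eu(fod)3 catalysis to give the bis(5,6-dihydropyranone) A1.
- For: it is convergent, the heterocycles arrive late, and each ring with its methoxy group forms in one operation. On ring-forming economy per pyranone it is stronger than the aldol, oxidation, lactonisation and methylation sequence used here.
- Against: A1 is at the dihydropyranone level, and dehydrogenation across C5'–C6' has no mild solution when C6' sits next to a quaternary carbon. The two neopentyl formyl groups are cis on a cyclobutane and can lactolise after the first addition.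
- Against: the cyclobutane with all four stereocentres must already exist in A2, so the hard part of the problem is untouched.
- Against: the diol must finally be oxidised to the diacid, and cis-1,4-diols tend to stop at the lactone.
- In exchange for its longer pyranone construction, the chosen route builds the pyranones at the aromatic oxidation level, carries C1 and C2 at the carboxyl level throughout, and makes the cyclobutane itself in the key step.

Alternative 2: The cyclobutane is cut at C1–C4 and C2–C3, and the two methyl groups are tied back as a thiolane. In the forward key step triplet-sensitised maleic anhydride A6 would add across the tetrasubstituted double bond of the dihydrothiophene A5 to give the doubly fused cyclobutane A4. Desulfurisation with Raney Ni and hydrolysis would follow.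
- For: two ring bonds form in one step, the anhydride delivers the cis-diacid directly, and the route is clearly shorter than the chosen one.
- Against: the 2-pyranones absorb and undergo cycloaddition and electrocyclisation themselves. The alkene of A5 is conjugated with both of them, so it should take the triplet energy in place of A6.
- Against: maleic anhydride normally adds to cyclic alkenes with the two rings anti, whereas A4 needs the anhydride on the same face as the thiolane.
- Against: Raney Ni is likely to reduce the pyranone double bonds.
- The face question is no easier there than in the chosen route. The chosen route offers thermal ground-state chemistry and a cis relation of the carboxyls that is structurally enforced.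

Alternative 3: The bonds C3–C6' and C4–C6' are cut, so that intact pyranones are delivered to two tertiary radicals. In the forward key step the diacid A8 would lose CO2 twice under [Ir(dF(CF3)ppy)2(dtbbpy)]PF6 and visible light, and each radical would attack C6' of the sulfonylpyranone A9 with loss of sulfinate to give A7.
- For: the pyranone is used as a finished building block. Trapping of the cyclobutyl radical from the open face puts the pyranone trans to the C1 and C2 substituents, which is what the target needs. On this point it is at least as good as the chosen route.
- Against: the second radical forms next to a quaternary carbon that already bears a pyranone, so addition should be slow and reduction should compete.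
- Against: ipso substitution at C6' of a sulfonylpyranone is not established.
- Against: A8 is itself a cyclobutane with two quaternary carbons, and C1 and C2 again need late oxidation from the diol level.
- The chosen route also has one unprecedented step, but its precursor is reached by well-precedented reactions and the final oxidation state is in place from the start.

Key step: step 10

Remark on stereochemistry: the target is meso, so no absolute control is needed. Every chiral intermediate is racemic and its SMILES shows relative configuration only.

Abbreviations: Pyr = 4-methoxy-3-methyl-2-oxo-2H-pyran-6-yl; PMB = 4-methoxybenzyl; Boc = tert-butoxycarbonyl.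

## Route

Step 1
Reactants: 1 buta-1,3-diene; 2 2,3-dimethylmaleic anhydride
Product: 3 cis-1,2-dimethylcyclohex-4-ene-1,2-dicarboxylic anhydride (meso)
Conditions: toluene, hydroquinone (cat.), sealed vessel, 190 °C
Reagents that add atoms: none
Why: Thermal Diels–Alder reaction; the cyclic Z-dienophile adds suprafacially, so the two new quaternary carbons are necessarily cis, and the tetrasubstituted dienophile is sluggish but reacts at this temperature with excess diene.

Step 2
Reactants: 3 cis-1,2-dimethylcyclohex-4-ene-1,2-dicarboxylic anhydride
Product: 4 cis-1,2-bis(hydroxymethyl)-1,2-dimethylcyclohex-4-ene (meso)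
Conditions: LiAlH4, THF, 0 °C to reflux; Fieser work-up
Reagents that add atoms: none
Why: Hydride reduction of a cyclic anhydride to the 1,4-diol; reflux carries the hindered lactone stage through, and neither the alkene nor the quaternary centres are touched.

Step 3
Reactants: 4 cis-1,2-bis(hydroxymethyl)-1,2-dimethylcyclohex-4-ene
Product: 5 cis-1,2-dimethylcyclohex-4-ene-1,2-dicarbaldehyde (meso)
Conditions: (COCl)2, DMSO, CH2Cl2, −78 °C; Et3N, −78 °C to rt
Reagents that add atoms: none
Why: Swern oxidation; both hydroxyls are converted to alkoxysulfonium ions before the base is added, so both are oxidised together without a lactol stage that could end as a lactone, and the aldehydes have no α-hydrogen to lose.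

Step 4
Reactants: 5 cis-1,2-dimethylcyclohex-4-ene-1,2-dicarbaldehyde; 6 ethyl 2-methylacetoacetate
Product: 8 diethyl 5,5'-(cis-1,2-dimethylcyclohex-4-ene-1,2-diyl)bis(5-hydroxy-2-methyl-3-oxopentanoate) as a diastereomer mixture, via sodium lithium dienolate 7 (not isolated)
Conditions: 6 (4 equiv), NaH, THF, 0 °C; n-BuLi, 0 °C; 5, −78 to 0 °C; aq. NH4Cl
Reagents that add atoms: none
Why: Aldol addition of a β-keto ester dianion through its terminal carbon to non-enolisable aldehydes; the oxide formed in the first addition can close onto the second formyl group as a lactolate, but this stays in equilibrium with the open form and should be drawn through by excess dianion at 0 °C, as in additions of excess organometallic reagents to lactols. The new carbinol and C2 centres are formed unselectively, which does not matter because they become sp2 carbons in step 5.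

Step 5
Reactants: 8 diethyl 5,5'-(cis-1,2-dimethylcyclohex-4-ene-1,2-diyl)bis(5-hydroxy-2-methyl-3-oxopentanoate)
Product: 10 6,6'-(cis-1,2-dimethylcyclohex-4-ene-1,2-diyl)bis(4-hydroxy-3-methyl-2H-pyran-2-one) (meso), via bis(3,5-dioxo ester) 9 (not isolated)
Conditions: Dess–Martin periodinane, CH2Cl2, 0 °C to rt; then DBU, toluene, rt to 60 °C; aq. HCl
Reagents that add atoms: none
Why: Dess–Martin oxidation of the two secondary alcohols gives the 3,5-dioxo esters, and DBU-induced lactonisation of the enolised 5-oxo group onto the ester gives the 4-hydroxy-2-pyranones, a standard pyranone construction. The lactonisation is irreversible and should outrun reversible aldol addition between the two side chains.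

Step 6
Reactants: 10 6,6'-(cis-1,2-dimethylcyclohex-4-ene-1,2-diyl)bis(4-hydroxy-3-methyl-2H-pyran-2-one)
Product: 11 cis-1,2-dimethyl-1,2-bis(Pyr)cyclohex-4-ene (meso)
Conditions: Me2SO4, K2CO3, acetone, reflux
Reagents that add atoms: dimethyl sulfate, COS(=O)(=O)OC
Why: O-Alkylation of the vinylogous acid; dimethyl sulfate with K2CO3 in acetone is the usual way to obtain the 4-methoxy-2-pyranone and not the 2-methoxy-4-pyranone isomer.

Step 7
Reactants: 11 cis-1,2-dimethyl-1,2-bis(Pyr)cyclohex-4-ene
Product: 14 meso-3,4-dimethyl-3,4-bis(Pyr)hexanedioic acid, via ozonide 12 (not isolated), via hexanedial 13 (not isolated)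
Conditions: O3, CH2Cl2, −78 °C, to first persistent blue; Me2S, −78 °C to rt; then NaClO2, NaH2PO4, 2-methylbut-2-ene, t-BuOH/H2O, rt
Reagents that add atoms: ozone, [O-][O+]=O; sodium chlorite, [Na+].[O-]Cl=O
Why: Ozonolysis of the isolated cis-disubstituted alkene, which is more electron-rich than the carbonyl-conjugated pyranone double bonds, followed by Pinnick oxidation of the crude dialdehyde under buffered conditions that the pyranones tolerate. The ring that held C3 and C4 cis is opened without touching them, so the diacid is meso.

Step 8
Reactants: 14 meso-3,4-dimethyl-3,4-bis(Pyr)hexanedioic acid; 15 4-methoxybenzylamine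
Product: 17 racemic 6-[(4-methoxybenzyl)amino]-3,4-dimethyl-6-oxo-3,4-bis(Pyr)hexanoic acid, via cyclic anhydride 16 (not isolated)
Conditions: Ac2O, 90 °C, then evaporate; 15 (1.05 equiv), THF, 0 °C to rt
Reagents that add atoms: none
Why: Dehydration with acetic anhydride should give the monomeric seven-membered anhydride because the four substituents on C3 and C4 favour ring closure (Thorpe–Ingold effect). Aminolysis of a cyclic anhydride stops at the mono-amide, which differentiates the two equivalent carboxyls while leaving C3 and C4 untouched.

Step 9
Reactants: 17 racemic 6-[(4-methoxybenzyl)amino]-3,4-dimethyl-6-oxo-3,4-bis(Pyr)hexanoic acid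
Product: 19 meso 1-(4-methoxybenzyl)-4,5-dimethyl-4,5-bis(Pyr)azepane-2,7-dione (methyls cis), via mixed acetic anhydride 18 (not isolated)
Conditions: Ac2O, NaOAc, 100 °C
Reagents that add atoms: none
Why: Classical cyclodehydration of an amic acid to an imide through the mixed anhydride, with acetate converting any isoimide into the imide. Closure of the seven-membered ring is helped by the same geminal substitution, and the product is again meso.

Step 10
Reactants: 19 meso 1-(4-methoxybenzyl)-4,5-dimethyl-4,5-bis(Pyr)azepane-2,7-dione
Product: 21 3-(4-methoxybenzyl)-6,7-dimethyl-6,7-bis(Pyr)-3-azabicyclo[3.2.0]heptane-2,4-dione (meso; cis ring fusion; both methyls on the imide face), via dilithium bis-enolate 20 (not isolated)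
Conditions: LiN(iPr)2 (2.5 equiv), THF, −78 to −40 °C; CuCl2 (2.5 equiv), DMF, −78 °C to rt
Reagents that add atoms: none
Why: Proposed new method: the dialkylamide base removes one proton from each of the two imide α-methylene groups to give 20; the second deprotonation is at an amide-like carbonyl and therefore needs this strong base and not a silylamide. One-electron oxidation of one enolate by divalent copper gives an α-carbonyl radical that bonds to the carbon of the second enolate across the ring, and a second oxidation completes C1–C2; the closest known reaction type is the intramolecular oxidative coupling of open-chain diester bis-enolates with CuBr2, CuCl2 or I2 to cycloalkane-1,2-dicarboxylates, which has not been run transannularly on an imide. The one new bond divides the seven-membered ring into the cyclobutane, closed in a 4-exo fashion as seen from either enolate carbon, and the succinimide. The new stereocentres C1 and C2 must be cis to each other because the C(=O)–N–C(=O) bridge can only span one face of a four-membered ring. Their relation to C3 and C4, already fixed as the cis-dimethyl pair in 19, depends on the direction in which the ring folds; the fold that places the two small methyls on the concave face under the imide and the two larger pyranones on the convex face is expected to be preferred, and it gives the carbonyls cis to the methyls as the target requires. Site selectivity is secured by the substrate, since C3 and C4 bear no hydrogen and the pyranones have no C–H of comparable acidity. Ring closure should win over dimerisation because the geminal substituents at C3 and C4 hold the two enolate carbons within bonding reach, and moderate dilution supports this.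

Step 11
Reactants: 21 3-(4-methoxybenzyl)-6,7-dimethyl-6,7-bis(Pyr)-3-azabicyclo[3.2.0]heptane-2,4-dione
Product: 22 6,7-dimethyl-6,7-bis(Pyr)-3-azabicyclo[3.2.0]heptane-2,4-dione (meso; cis-fused; methyls on the imide face)
Conditions: (NH4)2Ce(NO3)6 (4 equiv), MeCN/H2O, 0 °C to rt
Reagents that add atoms: none
Why: Oxidative debenzylation: tetravalent cerium oxidises the electron-rich anisyl ring, water adds at the benzylic carbon and the hemiaminal releases the aldehyde. The electron-poor pyranones and the strained but saturated bicycle offer no comparably oxidisable site.

Step 12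
Reactants: 22 6,7-dimethyl-6,7-bis(Pyr)-3-azabicyclo[3.2.0]heptane-2,4-dione
Product: 23 tert-butyl 6,7-dimethyl-2,4-dioxo-6,7-bis(Pyr)-3-azabicyclo[3.2.0]heptane-3-carboxylate (meso)
Conditions: Boc2O, DMAP (cat.), MeCN, rt
Reagents that add atoms: di-tert-butyl dicarbonate, CC(C)(C)OC(=O)OC(=O)OC(C)(C)C
Why: DMAP-catalysed acylation of the acidic imide N–H; the resulting N-Boc imide is a strongly activated triacylamine that opens under conditions far milder than the parent imide needs.

Step 13
Reactants: 23 tert-butyl 6,7-dimethyl-2,4-dioxo-6,7-bis(Pyr)-3-azabicyclo[3.2.0]heptane-3-carboxylate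
Product: 25 racemic 2-[(tert-butoxycarbonyl)carbamoyl]-3,4-dimethyl-3,4-bis(Pyr)cyclobutane-1-carboxylic acid (both acyl groups cis to the methyls), via peroxy acid 24 (not isolated)
Conditions: LiOH, 30% H2O2, THF/H2O, 0 °C; Na2SO3; aq. HCl to pH 3
Reagents that add atoms: hydrogen peroxide, OO
Why: Hydroperoxide, a strong nucleophile of low basicity, attacks a ring carbonyl of the activated imide in preference to the hindered carbamate carbonyl, and sulfite reduces the peroxy acid. The two ring carbonyls are enantiotopic, so either opening gives the same racemate. The pyranones are spared by the low basicity, and C1 and C2 do not epimerise because the products are present as N-anion and carboxylate.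

Step 14
Reactants: 25 racemic 2-[(tert-butoxycarbonyl)carbamoyl]-3,4-dimethyl-3,4-bis(Pyr)cyclobutane-1-carboxylic acid
Product: 27 3,4-dimethyl-3,4-bis(Pyr)cyclobutane-1,2-dicarboxylic acid (meso target; carboxyls cis to each other and to both methyls), via primary amide acid 26 (not isolated)
Conditions: TFA, CH2Cl2, rt, then evaporate; NaNO2, 1 M aq. H2SO4/MeCN, 0 °C to rt
Reagents that add atoms: water, O
Why: Acidolysis removes the tert-butyl carbamate to leave the primary amide, and nitrosation converts it into an acyldiazonium ion that loses N2 on attack of water, possibly assisted by the neighbouring carboxyl (nitrosative deamidation). The conditions are cold and acidic, so the pyranones and the cis arrangement at C1 and C2 are retained.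

## Compound list

1 | buta-1,3-diene | C=CC=C | starting material
2 | 2,3-dimethylmaleic anhydride | CC1=C(C)C(=O)OC1=O | starting material
3 | cis-1,2-dimethylcyclohex-4-ene-1,2-dicarboxylic anhydride (meso) | C[C@]12CC=CC[C@@]1(C)C(=O)OC2=O | intermediate
4 | cis-1,2-bis(hydroxymethyl)-1,2-dimethylcyclohex-4-ene (meso) | C[C@]1(CO)CC=CC[C@@]1(C)CO | intermediate
5 | cis-1,2-dimethylcyclohex-4-ene-1,2-dicarbaldehyde (meso) | C[C@]1(C=O)CC=CC[C@@]1(C)C=O | intermediate
6 | ethyl 2-methylacetoacetate (racemic) | CCOC(=O)C(C)C(C)=O | starting material
7 | sodium lithium dienolate (dianion) of 6 | [Na+].[Li+].C=C([O-])C(C)=C([O-])OCC | intermediate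
8 | diethyl 5,5'-(cis-1,2-dimethylcyclohex-4-ene-1,2-diyl)bis(5-hydroxy-2-methyl-3-oxopentanoate), ring methyls cis, side-chain centres mixed | C[C@]1(C(O)CC(=O)C(C)C(=O)OCC)CC=CC[C@@]1(C)C(O)CC(=O)C(C)C(=O)OCC | intermediate
9 | diethyl 5,5'-(cis-1,2-dimethylcyclohex-4-ene-1,2-diyl)bis(2-methyl-3,5-dioxopentanoate) | C[C@]1(C(=O)CC(=O)C(C)C(=O)OCC)CC=CC[C@@]1(C)C(=O)CC(=O)C(C)C(=O)OCC | intermediate
10 | 6,6'-(cis-1,2-dimethylcyclohex-4-ene-1,2-diyl)bis(4-hydroxy-3-methyl-2H-pyran-2-one) (meso) | C[C@]1(c2cc(O)c(C)c(=O)o2)CC=CC[C@@]1(C)c1cc(O)c(C)c(=O)o1 | intermediate
11 | cis-1,2-dimethyl-1,2-bis(Pyr)cyclohex-4-ene (meso) | C[C@]1(c2cc(OC)c(C)c(=O)o2)CC=CC[C@@]1(C)c1cc(OC)c(C)c(=O)o1 | intermediate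
12 | ozonide (1,2,4-trioxolane) of 11 | C[C@]1(c2cc(OC)c(C)c(=O)o2)CC3OOC(C[C@@]1(C)c2cc(OC)c(C)c(=O)o2)O3 | intermediate
13 | meso-3,4-dimethyl-3,4-bis(Pyr)hexanedial | C[C@@](CC=O)(c1cc(OC)c(C)c(=O)o1)[C@@](C)(CC=O)c1cc(OC)c(C)c(=O)o1 | intermediate
14 | meso-3,4-dimethyl-3,4-bis(Pyr)hexanedioic acid | C[C@@](CC(=O)O)(c1cc(OC)c(C)c(=O)o1)[C@@](C)(CC(=O)O)c1cc(OC)c(C)c(=O)o1 | intermediate
15 | 4-methoxybenzylamine | COc1ccc(CN)cc1 | starting material
16 | cis-4,5-dimethyl-4,5-bis(Pyr)oxepane-2,7-dione (meso cyclic anhydride) | C[C@]1(c2cc(OC)c(C)c(=O)o2)CC(=O)OC(=O)C[C@@]1(C)c1cc(OC)c(C)c(=O)o1 | intermediate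
17 | 6-[(4-methoxybenzyl)amino]-3,4-dimethyl-6-oxo-3,4-bis(Pyr)hexanoic acid (racemic, C3 and C4 as in 14) | COc1ccc(CNC(=O)C[C@](C)(c2cc(OC)c(C)c(=O)o2)[C@@](C)(CC(=O)O)c2cc(OC)c(C)c(=O)o2)cc1 | intermediate
18 | mixed acetic anhydride of 17 | COc1ccc(CNC(=O)C[C@](C)(c2cc(OC)c(C)c(=O)o2)[C@@](C)(CC(=O)OC(C)=O)c2cc(OC)c(C)c(=O)o2)cc1 | intermediate
19 | meso 1-(4-methoxybenzyl)-4,5-dimethyl-4,5-bis(Pyr)azepane-2,7-dione (methyls cis) | C[C@]1(c2cc(OC)c(C)c(=O)o2)CC(=O)N(Cc2ccc(OC)cc2)C(=O)C[C@@]1(C)c1cc(OC)c(C)c(=O)o1 | intermediate
20 | dilithium bis-enolate of 19 | [Li+].[Li+].C[C@]1(c2cc(OC)c(C)c(=O)o2)C=C([O-])N(Cc2ccc(OC)cc2)C([O-])=C[C@@]1(C)c1cc(OC)c(C)c(=O)o1 | intermediate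
21 | 3-(4-methoxybenzyl)-6,7-dimethyl-6,7-bis(Pyr)-3-azabicyclo[3.2.0]heptane-2,4-dione, cis-fused, methyls on the imide face, pyranones on the other (meso) | C[C@]1(c2cc(OC)c(C)c(=O)o2)[C@@H]2C(=O)N(Cc3ccc(OC)cc3)C(=O)[C@@H]2[C@@]1(C)c1cc(OC)c(C)c(=O)o1 | intermediate
22 | 6,7-dimethyl-6,7-bis(Pyr)-3-azabicyclo[3.2.0]heptane-2,4-dione (configuration as in 21) | C[C@]1(c2cc(OC)c(C)c(=O)o2)[C@@H]2C(=O)NC(=O)[C@@H]2[C@@]1(C)c1cc(OC)c(C)c(=O)o1 | intermediate
23 | tert-butyl 6,7-dimethyl-2,4-dioxo-6,7-bis(Pyr)-3-azabicyclo[3.2.0]heptane-3-carboxylate (configuration as in 21) | C[C@]1(c2cc(OC)c(C)c(=O)o2)[C@@H]2C(=O)N(C(=O)OC(C)(C)C)C(=O)[C@@H]2[C@@]1(C)c1cc(OC)c(C)c(=O)o1 | intermediate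
24 | 2-[(tert-butoxycarbonyl)carbamoyl]-3,4-dimethyl-3,4-bis(Pyr)cyclobutane-1-carboperoxoic acid (racemic, acyl groups cis to the methyls) | COc1cc([C@@]2(C)[C@H](C(=O)NC(=O)OC(C)(C)C)[C@H](C(=O)OO)[C@@]2(C)c2cc(OC)c(C)c(=O)o2)oc(=O)c1C | intermediate
25 | 2-[(tert-butoxycarbonyl)carbamoyl]-3,4-dimethyl-3,4-bis(Pyr)cyclobutane-1-carboxylic acid (racemic, acyl groups cis to the methyls) | COc1cc([C@@]2(C)[C@H](C(=O)NC(=O)OC(C)(C)C)[C@H](C(=O)O)[C@@]2(C)c2cc(OC)c(C)c(=O)o2)oc(=O)c1C | intermediate
26 | 2-carbamoyl-3,4-dimethyl-3,4-bis(Pyr)cyclobutane-1-carboxylic acid (racemic, acyl groups cis to the methyls) | COc1cc([C@@]2(C)[C@H](C(N)=O)[C@H](C(=O)O)[C@@]2(C)c2cc(OC)c(C)c(=O)o2)oc(=O)c1C | intermediate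
27 | 3,4-dimethyl-3,4-bis(Pyr)cyclobutane-1,2-dicarboxylic acid, carboxyls cis to each other and to both methyls, pyranones on the other face (meso, CNP0574758.1) | COc1cc([C@@]2(C)[C@H](C(=O)O)[C@H](C(=O)O)[C@@]2(C)c2cc(OC)c(C)c(=O)o2)oc(=O)c1C | target

## Step count and least certain steps

Total: 14 steps. Longest linear sequence: 14 steps, from 1 and 2 to 27; 6 and 15 enter as purchased.

**Step 10 (key step).** Three things may go wrong. The second deprotonation may be incomplete, so that oxidation of a mono-enolate leads to chlorination at the α-carbon or to intermolecular coupling. Closure of the strained ring by radical–enolate bonding may reverse before the second oxidation. The ring may fold toward the pyranone face, so that the imide ends cis to the pyranones.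

The fallback separates the two enolisations and uses known reaction types, setting out from 19 and coming back at 21. One equivalent of LiN(SiMe3)2 in THF at −78 °C followed by N-bromosuccinimide should give 3-bromo-1-(4-methoxybenzyl)-4,5-dimethyl-4,5-bis(Pyr)azepane-2,7-dione F1 by α-bromination of an imide enolate. A second equivalent of LiN(SiMe3)2 then enolises the remaining α-methylene group of the bromo imide F1 and its carbon displaces bromide across the ring to give 21. This is an intramolecular enolate alkylation of the kind that closes cyclobutanes from 4-halo carbonyl compounds. The displacement occurs at a carbon next to a quaternary centre, but it is α to a carbonyl and intramolecular. The face question is the same as in the main step.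

**Step 5.** Aldol condensation between the two side chains may compete with lactonisation under DBU, because 9 is a 1,4-diketone with two active methylene groups. Over-oxidation of those methylene groups by the periodinane is the second concern.

The fallback forms the pyranones without base, setting out from 5 and coming back at 10. The lithium dienolate of 2,2,5,6-tetramethyl-4H-1,3-dioxin-4-one is added to 5 to give the bis(hydroxyalkyl)dioxinone F2 as a diastereomer mixture. Dess–Martin oxidation then gives the bis(oxoalkyl)dioxinone F3 from it. Heating F3 in toluene at 110 °C expels acetone from each dioxinone, and the acylketene formed is captured by the enol of the neighbouring ketone to give the 4-hydroxy-2-pyranone 10 under neutral conditions.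

**Step 9.** Closure of the seven-membered imide may be slow, so that N-acetylation of the amide or oligomeric anhydride formation takes over at 100 °C.

The fallback replaces thermal dehydration by an anionic acyl transfer, setting out from 17 and coming back at 19. The acid is esterified with trimethylsilyldiazomethane to give methyl 6-[(4-methoxybenzyl)amino]-3,4-dimethyl-6-oxo-3,4-bis(Pyr)hexanoate F4 as the only new compound. LiN(SiMe3)2 in THF at 0 °C then deprotonates the amide N–H, which attacks the ester with loss of methoxide and closes the imide 19.

**Step 14.** Nitrosation may be slow at the hindered amide, or the nitrosating agent may attack C5' of the electron-rich side of the pyranones.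

The fallback uses neighbouring-group hydrolysis, setting out from 25 and coming back at 27. After removal of the Boc group with TFA to give 26, warming in aqueous HCl/dioxane lets the cis carboxyl attack the protonated amide. Ammonia leaves and the cis-fused 6,7-dimethyl-6,7-bis(Pyr)-3-oxabicyclo[3.2.0]heptane-2,4-dione F5 forms, which the aqueous acid hydrolyses to 27. This is the known carboxyl-assisted hydrolysis of amic acids. Reclosure to imide 22 is the competing process to watch.

**Step 7.** Ozone may attack the methoxy-substituted pyranone double bonds once the cyclohexene is consumed, so over-oxidation is the risk.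

The fallback replaces ozonolysis by dihydroxylation and glycol cleavage, setting out from 11 and coming back at the non-isolated dialdehyde 13. Catalytic OsO4 with N-methylmorpholine N-oxide in acetone/water should dihydroxylate only the isolated alkene to give cis-4,5-dimethyl-4,5-bis(Pyr)cyclohexane-1,2-diol F6 as the cis-diol. NaIO4 then cleaves it to 13, which is oxidised under the Pinnick conditions of step 7.

## Further compounds

F1 | step 10 | 3-bromo-1-(4-methoxybenzyl)-4,5-dimethyl-4,5-bis(Pyr)azepane-2,7-dione (racemic, configuration at the bromo carbon open) | C[C@]1(c2cc(OC)c(C)c(=O)o2)C(Br)C(=O)N(Cc2ccc(OC)cc2)C(=O)C[C@@]1(C)c1cc(OC)c(C)c(=O)o1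
F2 | step 5 | 6,6'-[(cis-1,2-dimethylcyclohex-4-ene-1,2-diyl)bis(2-hydroxyethane-2,1-diyl)]bis(2,2,5-trimethyl-4H-1,3-dioxin-4-one) | C[C@]1(C(O)CC2=C(C)C(=O)OC(C)(C)O2)CC=CC[C@@]1(C)C(O)CC1=C(C)C(=O)OC(C)(C)O1
F3 | step 5 | 6,6'-[(cis-1,2-dimethylcyclohex-4-ene-1,2-diyl)bis(2-oxoethane-2,1-diyl)]bis(2,2,5-trimethyl-4H-1,3-dioxin-4-one) | C[C@]1(C(=O)CC2=C(C)C(=O)OC(C)(C)O2)CC=CC[C@@]1(C)C(=O)CC1=C(C)C(=O)OC(C)(C)O1
F4 | step 9 | methyl 6-[(4-methoxybenzyl)amino]-3,4-dimethyl-6-oxo-3,4-bis(Pyr)hexanoate (racemic) | COc1ccc(CNC(=O)C[C@](C)(c2cc(OC)c(C)c(=O)o2)[C@@](C)(CC(=O)OC)c2cc(OC)c(C)c(=O)o2)cc1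
F5 | step 14 | 6,7-dimethyl-6,7-bis(Pyr)-3-oxabicyclo[3.2.0]heptane-2,4-dione (cis-fused, methyls on the anhydride face) | C[C@]1(c2cc(OC)c(C)c(=O)o2)[C@@H]2C(=O)OC(=O)[C@@H]2[C@@]1(C)c1cc(OC)c(C)c(=O)o1
F6 | step 7 | cis-4,5-dimethyl-4,5-bis(Pyr)cyclohexane-1,2-diol (cis-diol, face relative to the methyls open) | C[C@]1(c2cc(OC)c(C)c(=O)o2)CC(O)C(O)C[C@@]1(C)c1cc(OC)c(C)c(=O)o1
A1 | alternative 1 | bis(4-methoxy-3-methyl-2-oxo-5,6-dihydro-2H-pyran-6-yl)cyclobutane with C1 and C2 as the acetonide-protected diol (C6' centres undefined) | C[C@]1(C3CC(OC)=C(C)C(=O)O3)[C@@H]2COC(C)(C)OC[C@@H]2[C@@]1(C)C1CC(OC)=C(C)C(=O)O1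
A2 | alternative 1 | cyclobutane cis-dialdehyde with C1 and C2 as the acetonide-protected diol | C[C@]1(C=O)[C@@H]2COC(C)(C)OC[C@@H]2[C@@]1(C)C=O
A3 | alternative 1 | 1,3-dimethoxy-2-methyl-1-(trimethylsilyloxy)buta-1,3-diene | C=C(OC)C(C)=C(OC)O[Si](C)(C)C
A4 | alternative 2 | thiolane-fused and anhydride-fused bis(Pyr)cyclobutane, both rings on the face opposite the pyranones | S1C[C@]2(c3cc(OC)c(C)c(=O)o3)[C@@H]3C(=O)OC(=O)[C@@H]3[C@@]2(C1)c1cc(OC)c(C)c(=O)o1
A5 | alternative 2 | 3,4-bis(Pyr)-2,5-dihydrothiophene | COc1cc(C2=C(c3cc(OC)c(C)c(=O)o3)CSC2)oc(=O)c1C
A6 | alternative 2 | maleic anhydride | O=C1OC(=O)C=C1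
A7 | alternative 3 | bis(Pyr)cyclobutane with C1 and C2 as the acetonide-protected diol | C[C@]1(c3cc(OC)c(C)c(=O)o3)[C@@H]2COC(C)(C)OC[C@@H]2[C@@]1(C)c1cc(OC)c(C)c(=O)o1
A8 | alternative 3 | 3,4-dimethylcyclobutane-3,4-dicarboxylic acid with C1 and C2 as the acetonide-protected diol | C[C@]1(C(=O)O)[C@@H]2COC(C)(C)OC[C@@H]2[C@@]1(C)C(=O)O
A9 | alternative 3 | 4-methoxy-3-methyl-6-(phenylsulfonyl)-2H-pyran-2-one | COc1cc(S(=O)(=O)c2ccccc2)oc(=O)c1C
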